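**Falling product.** In the noon run J read 30.4% of the Z charge at 0.667 h, then 23.6% at 2.50 h, while G read higher at each sampling. This flask is that run carried on.

in all of them: Z 38 mM; D 95 µM
- noon: Q 38 mM; the very flask that is asked about, followed so far
- flask: Q 38.0 mM; time 8.0 h

noon run (percent of the Z charged)

| time / h | J / % | G / % | Z / % |
|---|---|---|---|
| 0.200 | 18.8 | 2.2 | 75.4 |
| 0.333 | 24.6 | 4.4 | 64.5 |
| 0.667 | 30.4 | 11.0 | 47.5 |
| 1.33 | 29.0 | 22.9 | 31.3 |
| 2.50 | 23.6 | 32.0 | 21.4 |

(standard deviation of a reading: 0.3 percentage points)

- share of J in J plus G at 2.5 min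
- share of J in J plus G at 8.0 h
- which of J and G there is more of at 8.0 h



**The gap.** I reckoned the small term: the fraction of the Z charge found in neither Z, J nor G. In the noon run it grew from 16.8% at 1.33 h to 23.0% at 2.50 h. I assumed Z and Q leave together, one for one. My leak constant is the gap's gain per hour over the mean fraction of Z times the mean fraction of Q left: 0.251 h⁻¹. With Q held at its charge, a pseudo-first-order view, Z's leak half-time is 2.76 h.

**Turning time.** The time 8.0 h is longer than that half-time, so the leak takes Z that could have fed J. I expected the J share to fall below the last reading's 42.4%, with G ahead. That was a direction, not a number.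

**Turning Q.** By hand, the leak half-time with Q held at its charge goes as one over that charge.

**The forecast.** It gave a J share of 98% at 2.5 min and of 38% at 8.0 h, with G ahead. It put the gap “apparently directly from Z”, whereas I charged it to Q as well.

**The result.** This flask gave a J share of 98.1% at 2.5 min and of 31.3% at 8.0 h, with G at 35.9% and J at 16.3% of the Z charge. The late forecast stood 6.7 percentage points too high.

    Z + D ⇌ J + D, rate k1*[Z]*[D] forward; the back reaction follows from the equilibrium constant (K = 1.20, k = 14000 L mol⁻¹ h⁻¹)
    J + D ⇌ G + D, rate k2*[D]*[J] forward; the back reaction follows from the equilibrium constant (K = 2.00, k = 9800 L mol⁻¹ h⁻¹)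
    D → L (k = 0.170 h⁻¹)
    Z + Q → E (k = 6.80 L mol⁻¹ h⁻¹)

**Leak reused.** From 4.00 h to 8.00 h in this flask, the leak constant with mean Z and mean Q gives 9.02% of the Z charge, and E gained 8.9 points. The neighbour flask held 150 mM of Q, 3.95 equiv, so its leak half-time with Q held at its charge is 0.699 h, shorter than 8.0 h. At 8.00 h that neighbour held Z 1.70%, G 17.6% and E 74.8%, and its J share was 25.0%.

The runs are simulated for substances that don't exist, noise included.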